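# Proposed synthesis of CNP0115253.1 (target 22) by late cobalt-mediated construction of the catechol ring

## Analysis of the target

The target 22 is a 2,3,4-trisubstituted oxolane, numbered here O1, C2, C3, C4, C5. C2 carries the 3,4-dihydroxyphenyl ring, C3 the hydroxymethyl carbon C6, C4 a tertiary hydroxyl and the benzylic carbon C7 of the 3,4-dimethoxyphenyl ring, and C5 is a methylene. The three stereocentres are contiguous and all R. The aryl group on C2, the CH2OH on C3 and the OH on C4 lie on one face, and the dimethoxybenzyl group alone on the other, so C2/C3 are cis, the less stable arrangement. The free catechol is easily oxidised, above all as its anion. C2 is a benzylic ether carbon para to a phenolic oxygen, so acid can open the C2–O1 bond to a quinone-methide-type cation and reclose it to the 2,3-trans isomer. The two arenes differ (catechol against dimethyl ether), which rules out a late demethylation, and benzyl protection of the catechol would require hydrogenolysis next to the C2–O1 bond. The main difficulty is to set three adjacent centres, one of them a fully substituted carbinol, while keeping the sensitive cis C2 centre intact. The strategy rests on the fact that C2 bears a single exocyclic carbon substituent, an arene. An ethynyl group can stand in for it until all stereocentres are in place, and its two carbons then become the ipso and one ortho carbon of the catechol ring.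

## Retrosynthetic reasoning

**22 from 21.** Only silicon–oxygen bonds are cut. The catechol, the primary alcohol and the tertiary alcohol are all masked as silyl ethers in 21, so a single buffered fluoride treatment releases 22 without acid, strong base or hydrogen.

**21 from 18 and 19.** Two C–C bonds of the catechol ring are cut, those joining the ipso carbon and its ortho neighbour to the two methylene carbons of diene 19. This places the arene construction after every stereocentre, so the acid-labile para-oxygenated benzylic ether never sees the earlier steps. The forward reaction has to join a hindered terminal alkyne and an electron-rich diene in a [4+2] sense to cyclohexadiene 20 and then dehydrogenate 20 to 21. Diene 19 is symmetric, so no regiochemical question arises.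

**18 from 17 and 16.** The tertiary hydroxyl of 17 is capped with the same trimethylsilyl group that 19 carries, which keeps the cobalt/zinc medium aprotic. 17 comes from 16 by removal of the alkyne silyl group. These are adjustments only.

**16 from 14 through 15.** The C4–C5 bond is cut. C5 is a one-carbon unit already attached to O1, so closing the ring by carbon–carbon bond formation at the ketone carbon C4 creates the tertiary alcohol and the ring in one operation. The forward reaction has to turn the O,S-acetal of 14 into the α-chloro ether 15, add its reduced form to the ketone, and set C4 with the OH cis to the C6 arm.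

**14 from 10 and 11.** The C4–C7 bond is cut next to the carbonyl. The dimethoxybenzyl group then arrives as the Grignard reagent 12 made from the commercial chloride 11, and the N-methoxy-N-methylamide 10 stops the addition at the ketone stage through 13.

**10 from 9 from 8.** The (methylsulfanyl)methyl ether of 10 installs the latent C5 on O1, and the amide of 9 replaces the auxiliary of 8. Both changes are made before the ketone exists, so the base-sensitive β-oxygenated ketone is formed late and handled only under neutral conditions.

**8 from 4 and 5; 4 from 1 and 2.** The C2–C3 bond is cut as a syn-aldol between the enolate 6 of imide 4 and ynal 5. This sets C2 and C3 together, in the cis sense needed in the ring, under control of the auxiliary 1. Acid 2 supplies C4, C3 and C6 with the C6 oxygen already protected.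

## Alternatives that were turned down

**Alternative 1:** The C4–C5 bond and the C7–aryl bond are made together at an alkenyl boronate in which C4=C7 is the double bond. A silylmethyl Grignard reagent forms the boron ate complex. An arylpalladium species generated from an aryl triflate with Pd(OAc)2 and MandyPhos then triggers a 1,2-shift of the CH2Si group from boron to C4 while the aryl group bonds to C7, giving the tertiary boronic ester A1. In its favour, the quaternary centre C4 and both of its carbon arms arise in one catalyst-controlled step, and oxidation of the C–B bond gives the tertiary OH with retention. Against it for this target: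
- The boron sits on a 1,1-disubstituted alkene next to the branched C3, where ate-complex formation and migration are slow and the catalyst must override the existing centres.
- After A1 the route still needs oxidation of a hindered tertiary boronate, oxidation of the C–Si bond, selective activation of C5–OH, ring closure from the C2 oxygen, and hydrogenolysis of three benzyl ethers beside the doubly activated C2–O1 bond.
- The electron-rich aryl group on C2 is carried through all of these steps.

On control of C4 this alternative is stronger than the substrate-controlled ring closure used here. The chosen strategy offers in return a ring closure that forms C4–C5 directly on O1, one step after the key step, and no hydrogenolysis.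

**Alternative 2:** The C2–C3 bond is made photochemically. An excited aryl aldehyde adds across the unsubstituted double bond of a 3-benzylfuran to give the cis-fused oxetane A2 with the aryl group exo, the oxetane oxygen being bonded to the future C6. It is the shortest way to the cis C2/C3 relationship and starts from simple achiral materials, and on step count for that bond it is stronger than the aldol used here. Against it:
- The photoadduct is racemic, so absolute configuration would need a resolution.
- The furan offers two double bonds.
- The wrong oxygen is attached where the target has the C5–O1 bond. The acetal must be opened, C6 reduced, the enol ether oxidised at C4 with facial control, and the ring rebuilt from the C2 oxygen, all on an acid-labile benzylic oxetane.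

The chosen strategy gives the absolute configuration from an auxiliary and forms the ring with the correct oxygen connectivity in one step.

**Alternative 3:** The C2–C3 and O1–C5 bonds are made by carbene catalysis. A chiral triazolium-derived carbene converts an enal into a homoenolate equivalent that adds to an aryl aldehyde, and the alkoxide closes the γ-lactone A3 with the 2,3-cis relationship. It needs no auxiliary and sets two centres catalytically from two aldehydes, which is stronger on atom and step economy for C2/C3. Against it:
- Electron-rich 3,4-dialkoxybenzaldehydes are poor acceptors, and cis/trans and enantiomer control in such annulations are uneven.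
- C4 must then be built on the lactone enolate, where the second electrophile enters anti to the C6 arm. Hydroxylation after benzylation would therefore give the wrong C4 epimer.
- The lactone carbonyl must be reduced to the C5 methylene by Lewis-acidic reduction next to the ionisable C2.
- The benzyl ethers again need hydrogenolysis.

The chosen strategy sets C4 in the required sense during ring closure and never exposes the arylated C2 to acid or hydrogen.

Key step: step 9

Assumption: 3-(tert-butyldimethylsilyloxy)propanoic acid 2 and 2,3-bis(trimethylsilyloxy)buta-1,3-diene 19 are taken as catalogue compounds; if 2 had to be made, it would add two steps from methyl 3-hydroxypropanoate.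

## Route

Step 1
Reactants: 1 (R)-4-benzyloxazolidin-2-one; 2 3-(tert-butyldimethylsilyloxy)propanoic acid
Product: 4 (R)-4-benzyl-3-[3-(tert-butyldimethylsilyloxy)propanoyl]oxazolidin-2-one, via mixed pivalic anhydride 3 (not isolated)
Conditions: PivCl, Et3N, THF, −20 °C; then LiCl, 1, −20 °C → rt
Reagents that add atoms: none
Why: N-acylation of the oxazolidinone through the mixed pivalic anhydride; attack occurs at the less hindered carbonyl of 3, and the silyl ether is untouched under these mild basic conditions.

Step 2
Reactants: 4 (R)-4-benzyl-3-[3-(tert-butyldimethylsilyloxy)propanoyl]oxazolidin-2-one; 5 3-(trimethylsilyl)prop-2-ynal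
Product: 8 (R)-4-benzyl-3-[(2R,3R)-2-[(tert-butyldimethylsilyloxy)methyl]-3-hydroxy-5-(trimethylsilyl)pent-4-ynoyl]oxazolidin-2-one, via dibutylboron (Z)-enolate 6 (not isolated), via dibutylboron aldolate 7 (not isolated)
Conditions: Bu2BOTf, i-Pr2NEt, CH2Cl2, −78 → 0 °C; 5, −78 → 0 °C; then pH 7 phosphate buffer, MeOH, H2O2, 0 °C
Reagents that add atoms: none
Why: Evans syn-aldol: the (Z)-boron enolate 6 reacts through a Zimmerman–Traxler chair on the face away from the benzyl group of the (R)-auxiliary, which sets the future C3 and C2 together as 2R,3R (syn, hence cis in the later ring). The covalent boron enolate should not expel the β-silyloxy group at low temperature, and ynals are reactive, unhindered acceptors.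

Step 3
Reactants: 8 (R)-4-benzyl-3-[(2R,3R)-2-[(tert-butyldimethylsilyloxy)methyl]-3-hydroxy-5-(trimethylsilyl)pent-4-ynoyl]oxazolidin-2-one
Product: 9 (2R,3R)-2-[(tert-butyldimethylsilyloxy)methyl]-3-hydroxy-N-methoxy-N-methyl-5-(trimethylsilyl)pent-4-ynamide
Conditions: MeONHMe·HCl, AlMe3, CH2Cl2, −15 → 0 °C; aq. potassium sodium tartrate
Reagents that add atoms: N,O-dimethylhydroxylamine hydrochloride, CNOC.Cl
Why: Aluminium-amide transamination to the Weinreb amide; the free β-hydroxyl directs the aluminium reagent to the exocyclic carbonyl, and the auxiliary 1 is recovered. Neither stereocentre is touched.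

Step 4
Reactants: 9 (2R,3R)-2-[(tert-butyldimethylsilyloxy)methyl]-3-hydroxy-N-methoxy-N-methyl-5-(trimethylsilyl)pent-4-ynamide
Product: 10 (2R,3R)-2-[(tert-butyldimethylsilyloxy)methyl]-N-methoxy-N-methyl-3-[(methylsulfanyl)methoxy]-5-(trimethylsilyl)pent-4-ynamide
Conditions: Me2S, (BzO)2, MeCN, 0 °C
Reagents that add atoms: dimethyl sulfide, CSC
Why: Pummerer-type (methylsulfanyl)methylation: the acyloxysulfonium salt from Me2S and the peroxide collapses to the thionium ion, which the secondary alcohol traps. The conditions are weakly acidic and non-oxidising toward the carbinol, so the silyl groups and the stereocentres are safe.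

Step 5
Reactants: 10 (2R,3R)-2-[(tert-butyldimethylsilyloxy)methyl]-N-methoxy-N-methyl-3-[(methylsulfanyl)methoxy]-5-(trimethylsilyl)pent-4-ynamide; 11 4-(chloromethyl)-1,2-dimethoxybenzene
Product: 14 (3R,4R)-3-[(tert-butyldimethylsilyloxy)methyl]-1-(3,4-dimethoxyphenyl)-4-[(methylsulfanyl)methoxy]-6-(trimethylsilyl)hex-5-yn-2-one, via benzylic Grignard reagent 12 (not isolated), via chloromagnesium hemiaminal 13 (not isolated)
Conditions: 11, Mg, THF, 0 °C (slow addition); then 10, THF, −78 → 0 °C; aq. NH4Cl
Reagents that add atoms: none
Why: Weinreb ketone synthesis: the chelated tetrahedral adduct 13 survives until the quench, so the enolisable, β-oxygenated ketone 14 is never exposed to the basic reagent and C3 should not epimerise or eliminate. Slow, cold formation of 12 limits Wurtz coupling.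

Step 6
Reactants: 14 (3R,4R)-3-[(tert-butyldimethylsilyloxy)methyl]-1-(3,4-dimethoxyphenyl)-4-[(methylsulfanyl)methoxy]-6-(trimethylsilyl)hex-5-yn-2-one
Product: 16 (3R,4R,5R)-4-[(tert-butyldimethylsilyloxy)methyl]-3-(3,4-dimethoxybenzyl)-5-[(trimethylsilyl)ethynyl]oxolan-3-ol, via chloromethyl ether 15 (not isolated)
Conditions: SO2Cl2 (1.05 equiv), cyclohexene, CH2Cl2, −78 → 0 °C; evaporate; then slow addition to SmI2 (2.5 equiv), THF, 0 °C → rt
Reagents that add atoms: none
Why: Sulfuryl chloride cleaves the O,S-acetal through a chlorosulfonium ion to the α-chloro ether 15 (cyclohexene takes up the sulfenyl chloride), and SmI2 then effects a samarium Barbier reaction in which the reduced alkoxymethyl carbon adds to the ketone in a 5-exo-trig closure that forms C4–C5. C4 should form with the OH cis to the C6 arm (4R in the ring numbering of the analysis), because the dimethoxybenzyl group turns away from C6 in the ring-like transition state and the trivalent samarium alkoxide can bridge to the C6 oxygen.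

Step 7
Reactants: 16 (3R,4R,5R)-4-[(tert-butyldimethylsilyloxy)methyl]-3-(3,4-dimethoxybenzyl)-5-[(trimethylsilyl)ethynyl]oxolan-3-ol
Product: 17 (3R,4R,5R)-4-[(tert-butyldimethylsilyloxy)methyl]-3-(3,4-dimethoxybenzyl)-5-ethynyloxolan-3-ol
Conditions: K2CO3, MeOH, rt
Reagents that add atoms: none
Why: Methanolysis of the C(sp)–Si bond; the primary tert-butyldimethylsilyl ether is stable to carbonate in methanol and no carbonyl group remains that could epimerise.

Step 8
Reactants: 17 (3R,4R,5R)-4-[(tert-butyldimethylsilyloxy)methyl]-3-(3,4-dimethoxybenzyl)-5-ethynyloxolan-3-ol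
Product: 18 tert-butyl{[(2R,3R,4R)-4-(3,4-dimethoxybenzyl)-2-ethynyl-4-(trimethylsilyloxy)oxolan-3-yl]methoxy}dimethylsilane
Conditions: 1-(trimethylsilyl)imidazole, CH2Cl2, rt
Reagents that add atoms: 1-(trimethylsilyl)imidazole, C[Si](C)(C)n1ccnc1
Why: Neutral O-silylation of the tertiary alcohol by the silylimidazole. It removes the only protic group before the cobalt step, and the trimethylsilyl ether leaves with the other silyl groups in step 10.

Step 9
Reactants: 18 tert-butyl{[(2R,3R,4R)-4-(3,4-dimethoxybenzyl)-2-ethynyl-4-(trimethylsilyloxy)oxolan-3-yl]methoxy}dimethylsilane; 19 2,3-bis(trimethylsilyloxy)buta-1,3-diene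
Product: 21 tert-butyl{[(2R,3R,4R)-2-[3,4-bis(trimethylsilyloxy)phenyl]-4-(3,4-dimethoxybenzyl)-4-(trimethylsilyloxy)oxolan-3-yl]methoxy}dimethylsilane, via cyclohexa-1,4-diene 20 (not isolated)
Conditions: 19 (2 equiv), CoBr2(dppe) (10 mol %), Zn (20 mol %), ZnI2 (20 mol %), CH2Cl2, rt; filter, evaporate; then DDQ (1.05 equiv), benzene, 0 °C → rt
Reagents that add atoms: none
Why: Zinc reduces the divalent cobalt bromide complex to monovalent cobalt and ZnI2 abstracts halide, giving a cationic cobalt–diphosphine fragment that binds diene 19 and the terminal alkyne of 18. Oxidative coupling gives a cobaltacycle, and reductive elimination closes the six-membered carbocycle of 20 in a formal [4+2] mode, forming both new C–C bonds between the alkyne carbons and the terminal carbons of the diene. The closest known reaction type is the cobalt-catalysed neutral [4+2] cycloaddition of unactivated terminal alkynes with 2-silyloxy- and 2,3-disubstituted buta-1,3-dienes, followed by dehydrogenation of the cyclohexa-1,4-diene with DDQ. DDQ removes hydride from a doubly allylic methylene of 20 and then a proton, which gives the arene with the two silyloxy groups para and meta to C2. No new stereocentre forms, and the symmetric diene leaves no regiochemical choice. The step needs cross-cycloaddition in preference to alkyne trimerisation, which the excess of the diene and the chelating diphosphine favour. It also needs the oxidant to act on 20 only: the bis(silyl enol ether) diene is a far better hydride donor than the C7 methylene or the newly benzylic C2–H, and the oxidant is limited to one equivalent in a non-polar solvent at low temperature. The medium is neutral and aprotic, so the C2 centre, which becomes ionisable only once the arene exists, should keep its configuration.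

Step 10
Reactants: 21 tert-butyl{[(2R,3R,4R)-2-[3,4-bis(trimethylsilyloxy)phenyl]-4-(3,4-dimethoxybenzyl)-4-(trimethylsilyloxy)oxolan-3-yl]methoxy}dimethylsilane
Product: 22 4-[(2R,3R,4R)-4-(3,4-dimethoxybenzyl)-4-hydroxy-3-(hydroxymethyl)oxolan-2-yl]benzene-1,2-diol
Conditions: Bu4NF, AcOH (1:1), THF, 0 °C → rt, argon
Reagents that add atoms: none
Why: Fluoride-induced cleavage of all four silyl ethers. The acetic acid buffer keeps the catechol protonated, which suppresses air oxidation and quinone-methide opening at C2, and the medium is not acidic enough to ionise the C2–O1 bond.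

## Compound list

1 | (R)-4-benzyloxazolidin-2-one | O=C1N[C@H](Cc2ccccc2)CO1 | starting material
2 | 3-(tert-butyldimethylsilyloxy)propanoic acid | OC(=O)CCO[Si](C)(C)C(C)(C)C | starting material
3 | 3-(tert-butyldimethylsilyloxy)propanoic pivalic anhydride | CC(C)(C)C(=O)OC(=O)CCO[Si](C)(C)C(C)(C)C | intermediate
4 | (R)-4-benzyl-3-[3-(tert-butyldimethylsilyloxy)propanoyl]oxazolidin-2-one | O=C(CCO[Si](C)(C)C(C)(C)C)N1C(=O)OC[C@H]1Cc1ccccc1 | intermediate
5 | 3-(trimethylsilyl)prop-2-ynal | C[Si](C)(C)C#CC=O | starting material
6 | dibutylboron (Z)-enolate of 4 | CCCCB(CCCC)O/C(=C\CO[Si](C)(C)C(C)(C)C)N1C(=O)OC[C@H]1Cc1ccccc1 | intermediate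
7 | dibutylboron aldolate of 8 | CCCCB(CCCC)O[C@@H](C#C[Si](C)(C)C)[C@H](C(=O)N1C(=O)OC[C@H]1Cc1ccccc1)CO[Si](C)(C)C(C)(C)C | intermediate
8 | (R)-4-benzyl-3-[(2R,3R)-2-[(tert-butyldimethylsilyloxy)methyl]-3-hydroxy-5-(trimethylsilyl)pent-4-ynoyl]oxazolidin-2-one | O[C@@H](C#C[Si](C)(C)C)[C@H](C(=O)N1C(=O)OC[C@H]1Cc1ccccc1)CO[Si](C)(C)C(C)(C)C | intermediate
9 | (2R,3R)-2-[(tert-butyldimethylsilyloxy)methyl]-3-hydroxy-N-methoxy-N-methyl-5-(trimethylsilyl)pent-4-ynamide | O[C@@H](C#C[Si](C)(C)C)[C@H](C(=O)N(C)OC)CO[Si](C)(C)C(C)(C)C | intermediate
10 | (2R,3R)-2-[(tert-butyldimethylsilyloxy)methyl]-N-methoxy-N-methyl-3-[(methylsulfanyl)methoxy]-5-(trimethylsilyl)pent-4-ynamide | CSCO[C@@H](C#C[Si](C)(C)C)[C@H](C(=O)N(C)OC)CO[Si](C)(C)C(C)(C)C | intermediate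
11 | 4-(chloromethyl)-1,2-dimethoxybenzene | COc1ccc(CCl)cc1OC | starting material
12 | (3,4-dimethoxybenzyl)magnesium chloride | COc1ccc(C[Mg]Cl)cc1OC | intermediate
13 | chloromagnesium hemiaminal from 10 and 12 (configuration at the hemiaminal carbon not defined) | CSCO[C@@H](C#C[Si](C)(C)C)[C@H](C(O[Mg]Cl)(Cc1ccc(OC)c(OC)c1)N(C)OC)CO[Si](C)(C)C(C)(C)C | intermediate
14 | (3R,4R)-3-[(tert-butyldimethylsilyloxy)methyl]-1-(3,4-dimethoxyphenyl)-4-[(methylsulfanyl)methoxy]-6-(trimethylsilyl)hex-5-yn-2-one | CSCO[C@@H](C#C[Si](C)(C)C)[C@H](C(=O)Cc1ccc(OC)c(OC)c1)CO[Si](C)(C)C(C)(C)C | intermediate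
15 | (3R,4R)-3-[(tert-butyldimethylsilyloxy)methyl]-4-(chloromethoxy)-1-(3,4-dimethoxyphenyl)-6-(trimethylsilyl)hex-5-yn-2-one | ClCO[C@@H](C#C[Si](C)(C)C)[C@H](C(=O)Cc1ccc(OC)c(OC)c1)CO[Si](C)(C)C(C)(C)C | intermediate
16 | (3R,4R,5R)-4-[(tert-butyldimethylsilyloxy)methyl]-3-(3,4-dimethoxybenzyl)-5-[(trimethylsilyl)ethynyl]oxolan-3-ol | COc1ccc(C[C@]2(O)CO[C@@H](C#C[Si](C)(C)C)[C@H]2CO[Si](C)(C)C(C)(C)C)cc1OC | intermediate
17 | (3R,4R,5R)-4-[(tert-butyldimethylsilyloxy)methyl]-3-(3,4-dimethoxybenzyl)-5-ethynyloxolan-3-ol | COc1ccc(C[C@]2(O)CO[C@@H](C#C)[C@H]2CO[Si](C)(C)C(C)(C)C)cc1OC | intermediate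
18 | tert-butyl{[(2R,3R,4R)-4-(3,4-dimethoxybenzyl)-2-ethynyl-4-(trimethylsilyloxy)oxolan-3-yl]methoxy}dimethylsilane | COc1ccc(C[C@]2(O[Si](C)(C)C)CO[C@@H](C#C)[C@H]2CO[Si](C)(C)C(C)(C)C)cc1OC | intermediate
19 | 2,3-bis(trimethylsilyloxy)buta-1,3-diene | C=C(O[Si](C)(C)C)C(=C)O[Si](C)(C)C | starting material
20 | tert-butyl{[(2R,3R,4R)-2-[4,5-bis(trimethylsilyloxy)cyclohexa-1,4-dien-1-yl]-4-(3,4-dimethoxybenzyl)-4-(trimethylsilyloxy)oxolan-3-yl]methoxy}dimethylsilane | COc1ccc(C[C@]2(O[Si](C)(C)C)CO[C@@H](C3=CCC(O[Si](C)(C)C)=C(O[Si](C)(C)C)C3)[C@H]2CO[Si](C)(C)C(C)(C)C)cc1OC | intermediate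
21 | tert-butyl{[(2R,3R,4R)-2-[3,4-bis(trimethylsilyloxy)phenyl]-4-(3,4-dimethoxybenzyl)-4-(trimethylsilyloxy)oxolan-3-yl]methoxy}dimethylsilane | COc1ccc(C[C@]2(O[Si](C)(C)C)CO[C@@H](c3ccc(O[Si](C)(C)C)c(O[Si](C)(C)C)c3)[C@H]2CO[Si](C)(C)C(C)(C)C)cc1OC | intermediate
22 | 4-[(2R,3R,4R)-4-(3,4-dimethoxybenzyl)-4-hydroxy-3-(hydroxymethyl)oxolan-2-yl]benzene-1,2-diol | COc1ccc(C[C@]2(O)CO[C@@H](c3ccc(O)c(O)c3)[C@H]2CO)cc1OC | target

## Step count and least certain steps

Total step count: 10. Longest linear sequence: 10 steps (2 → 22).

**Step 9 (key step).** The cycloaddition may stall through crowding of the propargylic centre by the cis C6 arm and the C4 silyl ether, or through loss of the enol silyl groups from 19 or 20 in the Lewis-acidic medium. Alkyne trimerisation may compete. In the second stage the oxidant may go on to abstract hydride from the newly benzylic C2–H, since the product is an electron-rich benzylic ether. The fallback builds a mono-oxygenated ring first and adds the second oxygen by oxidation: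
- It sets out from 18, which is combined with commercial 2-(trimethylsilyloxy)buta-1,3-diene under the same CoBr2(dppe)/Zn/ZnI2 system. This pairing and its para regiochemistry with the diphosphine ligand are the best established of this cycloaddition.
- Dehydrogenation then gives the 4-(trimethylsilyloxy)phenyl compound F1, and K2CO3 in methanol releases the phenol F2.
- Ortho-oxygenation of F2 with 2-iodoxybenzoic acid in DMF gives the ortho-quinone F3, which aqueous Na2S2O4 reduces to the catechol F4.
- The buffered fluoride conditions of step 10 return F4 to the route at 22.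

**Step 6.** Three things may go wrong: electrophilic chlorination at the doubly activated C7 methylene or the dimethoxyarene during the sulfide cleavage; protonation of the reduced carbon by the enolisable ketone in place of ring closure; and attack on the wrong face of the ketone. The fallback closes the ring first and adds the benzyl group to a cyclic ketone, where both neighbouring substituents shield the same face:
- It sets out from 9, which is treated with chloromethyllithium F5, generated in its presence from ICH2Cl and MeLi·LiBr at −78 °C, to give the chloromethyl ketone F6.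
- Ag2O in CH2Cl2 closes F6 by 5-exo-tet O-alkylation to the oxolan-3-one F7.
- Grignard reagent 12 is added to F7 in the presence of LaCl3·2LiCl at −78 °C, anti to the C2 and C3 substituents, and the route is rejoined at 16.

**Step 2.** The enolate may expel the β-silyloxy group, or conversion may be low with the sensitive ynal. The fallback brings C6 in as a vinyl group, which cannot be eliminated:
- It sets out from 1, which is acylated with (E)-but-2-enoyl chloride (n-BuLi, THF, −78 °C) to the crotonyl imide F8.
- The boron dienolate of F8 (Bu2BOTf, Et3N) reacts with 5 at its α-carbon to give the α-vinyl syn-aldol F9.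
- Transamination as in step 3 gives the amide F10.
- Ozonolysis of the vinyl group at −78 °C with NaBH4 work-up gives the diol F11.
- Silylation of the primary hydroxyl of F11 (TBSCl, imidazole, 0 °C) rejoins the route at 9.

**Step 10.** The catechol may be oxidised as its anion, C2 may epimerise through quinone-methide opening, and the primary silyl ether may cleave incompletely under the buffered conditions. The fallback isolates a stable ester before the final release:
- It sets out from 21, which is desilylated as in step 10. The crude product is acetylated directly (Ac2O, pyridine, DMAP) to the triacetate F12, which can be purified without special care.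
- Methanolysis of F12 with catalytic K2CO3 in degassed methanol at 0 °C under argon, quenched with an acidic resin, returns the route at 22.

## Further compounds

F1 | step 9 | tert-butyl{[(2R,3R,4R)-4-(3,4-dimethoxybenzyl)-4-(trimethylsilyloxy)-2-[4-(trimethylsilyloxy)phenyl]oxolan-3-yl]methoxy}dimethylsilane | COc1ccc(C[C@]2(O[Si](C)(C)C)CO[C@@H](c3ccc(O[Si](C)(C)C)cc3)[C@H]2CO[Si](C)(C)C(C)(C)C)cc1OC
F2 | step 9 | (3R,4R,5R)-4-[(tert-butyldimethylsilyloxy)methyl]-3-(3,4-dimethoxybenzyl)-5-(4-hydroxyphenyl)oxolan-3-ol | COc1ccc(C[C@]2(O)CO[C@@H](c3ccc(O)cc3)[C@H]2CO[Si](C)(C)C(C)(C)C)cc1OC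
F3 | step 9 | 4-[(2R,3R,4R)-3-[(tert-butyldimethylsilyloxy)methyl]-4-(3,4-dimethoxybenzyl)-4-hydroxyoxolan-2-yl]cyclohexa-3,5-diene-1,2-dione | COc1ccc(C[C@]2(O)CO[C@@H](C3=CC(=O)C(=O)C=C3)[C@H]2CO[Si](C)(C)C(C)(C)C)cc1OC
F4 | step 9 | 4-[(2R,3R,4R)-3-[(tert-butyldimethylsilyloxy)methyl]-4-(3,4-dimethoxybenzyl)-4-hydroxyoxolan-2-yl]benzene-1,2-diol | COc1ccc(C[C@]2(O)CO[C@@H](c3ccc(O)c(O)c3)[C@H]2CO[Si](C)(C)C(C)(C)C)cc1OC
F5 | step 6 | chloromethyllithium | [Li]CCl
F6 | step 6 | (3R,4R)-3-[(tert-butyldimethylsilyloxy)methyl]-1-chloro-4-hydroxy-6-(trimethylsilyl)hex-5-yn-2-one | O[C@@H](C#C[Si](C)(C)C)[C@H](C(=O)CCl)CO[Si](C)(C)C(C)(C)C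
F7 | step 6 | (4R,5R)-4-[(tert-butyldimethylsilyloxy)methyl]-5-[(trimethylsilyl)ethynyl]oxolan-3-one | O=C1CO[C@@H](C#C[Si](C)(C)C)[C@H]1CO[Si](C)(C)C(C)(C)C
F8 | step 2 | (R)-4-benzyl-3-[(E)-but-2-enoyl]oxazolidin-2-one | C/C=C/C(=O)N1C(=O)OC[C@H]1Cc1ccccc1
F9 | step 2 | (R)-4-benzyl-3-[(2R,3R)-2-ethenyl-3-hydroxy-5-(trimethylsilyl)pent-4-ynoyl]oxazolidin-2-one | O[C@@H](C#C[Si](C)(C)C)[C@H](C(=O)N1C(=O)OC[C@H]1Cc1ccccc1)C=C
F10 | step 2 | (2R,3R)-2-ethenyl-3-hydroxy-N-methoxy-N-methyl-5-(trimethylsilyl)pent-4-ynamide | O[C@@H](C#C[Si](C)(C)C)[C@H](C(=O)N(C)OC)C=C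
F11 | step 2 | (2R,3R)-3-hydroxy-2-(hydroxymethyl)-N-methoxy-N-methyl-5-(trimethylsilyl)pent-4-ynamide | O[C@@H](C#C[Si](C)(C)C)[C@H](C(=O)N(C)OC)CO
F12 | step 10 | 4-[(2R,3R,4R)-3-(acetoxymethyl)-4-(3,4-dimethoxybenzyl)-4-hydroxyoxolan-2-yl]-1,2-phenylene diacetate | COc1ccc(C[C@]2(O)CO[C@@H](c3ccc(OC(C)=O)c(OC(C)=O)c3)[C@H]2COC(C)=O)cc1OC
A1 | alternative 1 | tertiary pinacol boronic ester at C4 carrying the (isopropoxydimethylsilyl)methyl arm (C5), the 3,4-dimethoxybenzyl arm (C7), the benzyloxymethyl-substituted C3 and the tert-butyldimethylsilyloxy-substituted C2 with its 3,4-bis(benzyloxy)phenyl group | COc1ccc(C[C@](B2OC(C)(C)C(C)(C)O2)(C[Si](C)(C)OC(C)C)[C@H](COCc2ccccc2)[C@@H](O[Si](C)(C)C(C)(C)C)c2ccc(OCc3ccccc3)c(OCc3ccccc3)c2)cc1OC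
A2 | alternative 2 | exo-6-[3,4-bis(pivaloyloxy)phenyl]-4-(3,4-dimethoxybenzyl)-2,7-dioxabicyclo[3.2.0]hept-3-ene | O1[C@@H](c2ccc(OC(=O)C(C)(C)C)c(OC(=O)C(C)(C)C)c2)[C@H]2[C@@H]1OC=C2Cc1ccc(OC)c(OC)c1
A3 | alternative 3 | cis-5-[3,4-bis(benzyloxy)phenyl]-4-[(tert-butyldimethylsilyloxy)methyl]dihydrofuran-2(3H)-one | O=C1O[C@@H](c2ccc(OCc3ccccc3)c(OCc3ccccc3)c2)[C@@H](CO[Si](C)(C)C(C)(C)C)C1
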